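I nearly read the coupling as proportional to c(starting material), which is the pitfall. Its brake, at 2.0 mM against 0.029 mM, cancels that concentration, so the coupling is pseudo-first-order in partner for as long as c(starting material) stays high.

| setting | gamma | beta | delta | eta |
|---|---|---|---|---|
| starting material | 2.0 mM | 2.0 mM | 2.0 mM | 2.0 mM (fed, over 6.0 min) |
| partner | 1.00 equiv (in portions, 3, over 6.0 min) | 1.00 equiv (fed, over 6.0 min) | 1.00 equiv | 1.00 equiv |
| free catalyst | 0.2 mol% | 0.2 mol% | 0.2 mol% | 0.2 mol% |
| time | 10 min | 10 min | 10 min | 10 min |
| remark | first portion at the start, last at 6.0 min | all else is in the flask from the start; the feed brings no volume worth counting | everything together at the start | all else is in the flask from the start; the feed brings no volume worth counting |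

- the flask with the highest amount of target, in percent of the starting material charged ("all alike" if they lie within 1.5 percentage points) (gamma / beta / delta / eta / all alike)
- final target, as a percentage of the starting material charged, in gamma
- final target, as a percentage of the starting material charged, in beta
- final target, as a percentage of the starting material charged, in delta
- final target, as a percentage of the starting material charged, in eta

- for target the idle complex is counted in
- run time (gamma): 10 min

    starting material + partner + free catalyst → target + free catalyst, rate k1*[starting material]*[partner]*[free catalyst]/(1 + ([starting material]/sat1)) (sat1 = 0.029 mM, k1 = 3.6 × 10⁸ M⁻² s⁻¹)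
    free catalyst + target ⇌ idle complex (K2 = 460 M⁻¹, k2 = 23 M⁻¹ s⁻¹)
    target ⇌ isomer of the product (K3 = 2.9, k3 = 0.0075 s⁻¹)
    free catalyst → spent catalyst (k4 = 0.011 s⁻¹)

I followed one molecule through its forks, taking free catalyst to die at 0.011 s⁻¹ and the coupling constant as 3.6 × 10⁸ M⁻² s⁻¹.

1. Slope, delta. Free catalyst stood at 0.00400 mM, so partner fell at 0.0418 s⁻¹ and target rose at about 5.01 mM min⁻¹.

2. First fork. Partner's half-life was 0.277 min, shorter than the catalyst's 1.05 min. Integrating over the dying catalyst, a partner molecule escapes with chance exp(−reach), where the reach is that fresh-catalyst rate constant over the death constant: 3.80.

3. Knee and level. In delta I expected target to bend over towards its balance with the isomer of the product, with a relaxation half-life of 1.15 min, short against 10 min. The forward half-life of free target by binding to free catalyst, 130 min, was longer than by isomerisation, 1.5 min, so I let the second fork leave a formed molecule as target with chance 25.6 %. Delta's level: 25.1 %.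

4. Dosed partner. A portion entering at time t meets the reach shrunk by exp(−death constant × t). Averaged over gamma's portions, a partner molecule escaped with chance 51.5 %, so gamma: 12.4 %. I put beta's steady feed at the same mean escape: 12.4 %.

5. Eta. The coupling ceiling at mid-feed, 0.346 mM min⁻¹, about met the feed of starting material, 0.333 mM min⁻¹. So I took half of the partner as reacted by mid-feed and let the rest meet the shrunken reach: 18.1 %.

My ranking: delta.

The forecast named delta, with 13.7 % in gamma, 13 % in beta, 24.8 % in delta and 18.5 % in eta, on the ground that “The catalyst dies within a few minutes and works best when the partner concentration is high”. Its beta is higher than mine.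

The simulation gave delta: 14.8 % in gamma, 14.1 % in beta, 25.2 % in delta, 19.4 % in eta.

Catalyst death held beta's target down, as the largest single effect though not the main reason: with the step from free catalyst to spent catalyst struck out, beta gave 28.4 % against 14.1 %. The reach left 2.24 % of the partner by my reckoning, while delta held 3.46 %. A further flask like delta but with 0.400 equiv of partner kept starting material at 61.0 %, and there the reach promised target of 10.0 %. That flask held 2.46 % of its partner and 10.1 % of target.

(The numbers of this flask were drawn at random within sensible limits; the result is computed.)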